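Ring A is assembled last from non-aromatic parts. Its C5–C6–C7–C8 edge (H, OMe, OMe, O) maps onto C4–C3–C2–C1 of a 4-substituted 2,3-dimethoxycyclobutenone. The C4a=C8a fusion bond is the unsubstituted C5=C6 alkene of a 2-aryl-4-pyranone, so the synthesis rests on cutting C4a–C5 and C8–C8a. In one operation a palladium-catalysed coupling joins a squarate-derived 4-chlorocyclobutenone to a 5-stannylpyranone that already bears benzyl-protected ring B. Heating then opens the four-membered ring to a dienylketene, which closes onto pyranone C6 and aromatises to the 8-hydroxyflavone. O-Methylation at C8 and hydrogenolysis of the benzyl ether complete the target.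

Key step: step 8

Remark on the chemistry: the target has no stereocentre. The sp3 centres of 6, 13, 14, 15, 16 and 18 are transient, are handled as racemates (6 as a diastereomer mixture) and are all erased by the time 19 forms.

Step 1
Reactants: 1 3-hydroxy-4,5-dimethoxybenzoic acid
Product: 3 3-(benzyloxy)-4,5-dimethoxybenzoic acid, via benzyl ester 2 (not isolated)
Conditions: BnBr (2.3 equiv), K2CO3, DMF, 60 °C; then aq NaOH, MeOH, 60 °C; HCl to pH 2
Reagents that add atoms: benzyl bromide, BrCc1ccccc1; sodium hydroxide, [Na+].[OH-]
Why: Williamson-type O-alkylation benzylates both the phenoxide and the carboxylate, and saponification in the same flask then frees only the acid, because the aryl benzyl ether is inert to hydroxide.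

Step 2
Reactants: 3 3-(benzyloxy)-4,5-dimethoxybenzoic acid
Product: 4 3-(benzyloxy)-4,5-dimethoxybenzoyl chloride
Conditions: (COCl)2 (1.3 equiv), DMF (cat), CH2Cl2, 0 °C to rt; evaporation, used crude
Reagents that add atoms: oxalyl chloride, O=C(Cl)C(=O)Cl
Why: Acid chloride formation with oxalyl chloride under catalytic Vilsmeier-type activation runs at room temperature and touches neither the aryl methyl ethers nor the benzyl ether.

Step 3
Reactants: 5 (E)-4-methoxybut-3-en-2-one
Product: 7 (Z)-3-bromo-4-methoxybut-3-en-2-one, via dibromide 6 (not isolated)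
Conditions: Br2 (1.0 equiv), CH2Cl2, −78 to 0 °C; then Et3N (1.2 equiv), 0 °C to rt
Reagents that add atoms: bromine, BrBr
Why: Bromination–dehydrobromination of an enone (addition of Br2 across the enol-ether alkene, then E2 loss of HBr through the acidic α-hydrogen) puts bromine on C3 only, should give the Z isomer with acetyl and methoxy trans (a geometry that is lost again in step 4), and is done before ring B is present so that nuclear bromination of the trialkoxyarene cannot occur.

Step 4
Reactants: 7 (Z)-3-bromo-4-methoxybut-3-en-2-one; 4 3-(benzyloxy)-4,5-dimethoxybenzoyl chloride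
Product: 10 2-[3-(benzyloxy)-4,5-dimethoxyphenyl]-5-bromo-4H-pyran-4-one, via lithium enolate 8 (not isolated), via bromo diketone 9 (not isolated)
Conditions: 7 (2.2 equiv), LiN(SiMe3)2 (2.2 equiv), THF, −78 °C; 4 (1 equiv), −78 °C; AcOH quench, extraction; crude 9, TFA (10 vol %), CH2Cl2, rt
Reagents that add atoms: none
Why: Kinetic deprotonation of the methyl ketone and Claisen-type C-acylation by the acid chloride (the second equivalent of enolate takes up the acidic proton of the 1,3-diketone) follow the established γ-pyranone synthesis from 4-methoxybutenone, and acid then drives 6-endo oxa-Michael addition of the enol oxygen with loss of methanol, so that the vinylic bromine, a spectator throughout, ends unambiguously at C5.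

Step 5
Reactants: 10 2-[3-(benzyloxy)-4,5-dimethoxyphenyl]-5-bromo-4H-pyran-4-one
Product: 11 2-[3-(benzyloxy)-4,5-dimethoxyphenyl]-5-(tributylstannyl)-4H-pyran-4-one
Conditions: (Bu3Sn)2 (1.5 equiv), Pd(PPh3)4 (5 mol %), toluene, 110 °C; chromatography on Et3N-deactivated silica
Reagents that add atoms: hexabutyldistannane, CCCC[Sn](CCCC)(CCCC)[Sn](CCCC)(CCCC)CCCC
Why: Palladium-catalysed stannylation of a vinylic or heteroaryl bromide with a hexaalkyldistannane (oxidative addition, Sn–Sn transmetalation, reductive elimination) is established for bromo-2-pyranones and 5-halouracils, and the excess of distannane should hold back homocoupling.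

Step 6
Reactants: 12 dimethyl squarate (3,4-dimethoxycyclobut-3-ene-1,2-dione)
Product: 13 4-hydroxy-2,3-dimethoxycyclobut-2-en-1-one (racemic)
Conditions: LiAlH(OtBu)3 (1.05 equiv), THF, −78 to −20 °C; pH 7 phosphate buffer
Reagents that add atoms: none
Why: The bulky, mild hydride performs a single 1,2-reduction of the squarate ester because the remaining carbonyl is a deactivated vinylogous ester, the carbinol centre is formed racemic and disappears in step 8, and the neutral quench avoids acid-induced collapse to the semisquarate.

Step 7
Reactants: 13 4-hydroxy-2,3-dimethoxycyclobut-2-en-1-one (racemic)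
Product: 15 4-chloro-2,3-dimethoxycyclobut-2-en-1-one (racemic), via alkoxyiminium chloride 14 (not isolated)
Conditions: Me2C=C(Cl)NMe2 (1.1 equiv), CH2Cl2, 0 °C to rt; evaporation, residue taken up in 1,4-dioxane and used at once
Reagents that add atoms: 1-chloro-N,N,2-trimethylprop-1-en-1-amine, CC(C)=C(Cl)N(C)C
Why: Deoxychlorination of an alcohol with an α-chloroenamine is a known neutral method in which the hydroxyl adds to the derived keteniminium ion and chloride displaces the amide leaving group at the allylic, α-keto carbon, so that with no free acid, water or amine present the methyl enol ethers should survive and the C4 chloride, which keeps the vinylogous ester conjugation, should be the regioisomer obtained.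

Step 8
Reactants: 15 4-chloro-2,3-dimethoxycyclobut-2-en-1-one (racemic); 11 2-[3-(benzyloxy)-4,5-dimethoxyphenyl]-5-(tributylstannyl)-4H-pyran-4-one
Product: 19 2-[3-(benzyloxy)-4,5-dimethoxyphenyl]-8-hydroxy-6,7-dimethoxy-4H-chromen-4-one, via pyranonylcyclobutenone 16 (not isolated), via dienylketene 17 (not isolated), via cyclohexadienone 18 (not isolated)
Conditions: 15 (1.3 equiv), Pd2(dba)3 (2.5 mol %), P(2-furyl)3 (10 mol %), 1,4-dioxane (0.05 M), 50 °C, then 100 °C; aq KF work-up
Reagents that add atoms: none
Why: Proposed new method: zerovalent palladium inserts into the allylic, α-keto C–Cl bond of 15, the pyranon-5-yl group passes from tin to palladium (C5 is the electron-rich β-carbon of the ring enol ether, which should help this electrophilic substitution at carbon), and reductive elimination at the CH terminus of the oxocyclobutenyl ligand makes the C4a–C5 bond of 16. At 100 °C the C1–C4 σ bond of 16 breaks in a reversible four-electron conrotatory opening; only ketene 17, with the pyranonyl group turned inward, can react further, and reclosure of the outward isomer feeds material back to it. Ring A then closes by a thermal six-electron disrotatory electrocyclisation across the ketene C=C, the new C=CH bond and the pyranone C5=C6 bond (six-membered carbocycle, ketene carbon to pyranone C6, which is C8–C8a), and enolisation of 18 with loss of the C8a hydrogen gives the phenol. The closest known reaction type is the Stille-type coupling of 4-chlorocyclobutenones with alkenyl, aryl, furyl and thienyl stannanes followed by the same thermal benzannulation; new here are the 4-pyranon-5-yl stannane and closure onto a pyranone alkene, whose localised double-bond character should cost less than the dearomatisation of benzene or furan. No stereocentre is created in 19, since the sp3 centres of 16 and 18 are racemic and both are erased. Two selectivities are needed: coupling at CH and not at C(OMe) of the allyl unit, secured by the smaller substituent and by retention of the vinylogous ester, and closure at C6 only, secured because the other neighbour of the tin-bearing C5 is the carbonyl carbon C4, which cannot end a six-electron array.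

Step 9
Reactants: 19 2-[3-(benzyloxy)-4,5-dimethoxyphenyl]-8-hydroxy-6,7-dimethoxy-4H-chromen-4-one
Product: 20 2-[3-(benzyloxy)-4,5-dimethoxyphenyl]-6,7,8-trimethoxy-4H-chromen-4-one
Conditions: MeI (3 equiv), K2CO3 (2 equiv), acetone, reflux
Reagents that add atoms: iodomethane, CI
Why: Williamson O-methylation acts on the only free phenol of 19, so no site selectivity is required, and the pyranone and the benzyl ether are untouched by K2CO3.

Step 10
Reactants: 20 2-[3-(benzyloxy)-4,5-dimethoxyphenyl]-6,7,8-trimethoxy-4H-chromen-4-one
Product: 21 2-(3-hydroxy-4,5-dimethoxyphenyl)-6,7,8-trimethoxy-4H-chromen-4-one (target)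
Conditions: H2 (1 atm), Pd/C (10 wt %), EtOAc–MeOH, rt
Reagents that add atoms: none
Why: Catalytic hydrogenolysis of the aryl benzyl ether proceeds at room temperature and 1 atm, conditions under which the conjugated C2=C3 bond and the carbonyl of flavones are normally retained, provided that tin residues were removed after step 8.

Compound list
1 | 3-hydroxy-4,5-dimethoxybenzoic acid | COc1cc(C(=O)O)cc(O)c1OC | starting material
2 | benzyl 3-(benzyloxy)-4,5-dimethoxybenzoate | COc1cc(C(=O)OCc2ccccc2)cc(OCc2ccccc2)c1OC | intermediate
3 | 3-(benzyloxy)-4,5-dimethoxybenzoic acid | COc1cc(C(=O)O)cc(OCc2ccccc2)c1OC | intermediate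
4 | 3-(benzyloxy)-4,5-dimethoxybenzoyl chloride | COc1cc(C(=O)Cl)cc(OCc2ccccc2)c1OC | intermediate
5 | (E)-4-methoxybut-3-en-2-one | CO/C=C/C(C)=O | starting material
6 | 3,4-dibromo-4-methoxybutan-2-one (racemic diastereomer mixture) | COC(Br)C(Br)C(C)=O | intermediate
7 | (Z)-3-bromo-4-methoxybut-3-en-2-one | CO/C=C(\Br)C(C)=O | intermediate
8 | lithium (3Z)-3-bromo-4-methoxybuta-1,3-dien-2-olate | [Li+].[O-]C(=C)/C(Br)=C/OC | intermediate
9 | (4Z)-1-[3-(benzyloxy)-4,5-dimethoxyphenyl]-4-bromo-5-methoxypent-4-ene-1,3-dione (drawn as the diketo tautomer) | CO/C=C(\Br)C(=O)CC(=O)c1cc(OC)c(OC)c(OCc2ccccc2)c1 | intermediate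
10 | 2-[3-(benzyloxy)-4,5-dimethoxyphenyl]-5-bromo-4H-pyran-4-one | COc1cc(-c2cc(=O)c(Br)co2)cc(OCc2ccccc2)c1OC | intermediate
11 | 2-[3-(benzyloxy)-4,5-dimethoxyphenyl]-5-(tributylstannyl)-4H-pyran-4-one | CCCC[Sn](CCCC)(CCCC)c1coc(-c2cc(OC)c(OC)c(OCc3ccccc3)c2)cc1=O | intermediate
12 | dimethyl squarate (3,4-dimethoxycyclobut-3-ene-1,2-dione) | COC1=C(OC)C(=O)C1=O | starting material
13 | 4-hydroxy-2,3-dimethoxycyclobut-2-en-1-one (racemic) | COC1=C(OC)C(O)C1=O | intermediate
14 | N-{1-[(2,3-dimethoxy-4-oxocyclobut-2-en-1-yl)oxy]-2-methylpropylidene}-N-methylmethanaminium chloride (racemic) | COC1=C(OC)C(OC(C(C)C)=[N+](C)C)C1=O.[Cl-] | intermediate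
15 | 4-chloro-2,3-dimethoxycyclobut-2-en-1-one (racemic) | COC1=C(OC)C(Cl)C1=O | intermediate
16 | 2-[3-(benzyloxy)-4,5-dimethoxyphenyl]-5-(2,3-dimethoxy-4-oxocyclobut-2-en-1-yl)-4H-pyran-4-one (racemic) | COC1=C(OC)C(c2coc(-c3cc(OC)c(OC)c(OCc4ccccc4)c3)cc2=O)C1=O | intermediate
17 | 2-[3-(benzyloxy)-4,5-dimethoxyphenyl]-5-[(1E)-2,3-dimethoxy-4-oxobuta-1,3-dien-1-yl]-4H-pyran-4-one (ketene chain and pyranonyl group cis across the C=CH bond) | O=C=C(OC)/C(OC)=C\c1coc(-c2cc(OC)c(OC)c(OCc3ccccc3)c2)cc1=O | intermediate
18 | 2-[3-(benzyloxy)-4,5-dimethoxyphenyl]-6,7-dimethoxy-4H-chromene-4,8(8aH)-dione (racemic) | COC1=C(OC)C(=O)C2OC(c3cc(OC)c(OC)c(OCc4ccccc4)c3)=CC(=O)C2=C1 | intermediate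
19 | 2-[3-(benzyloxy)-4,5-dimethoxyphenyl]-8-hydroxy-6,7-dimethoxy-4H-chromen-4-one | COc1cc(-c2cc(=O)c3cc(OC)c(OC)c(O)c3o2)cc(OCc2ccccc2)c1OC | intermediate
20 | 2-[3-(benzyloxy)-4,5-dimethoxyphenyl]-6,7,8-trimethoxy-4H-chromen-4-one | COc1cc(-c2cc(=O)c3cc(OC)c(OC)c(OC)c3o2)cc(OCc2ccccc2)c1OC | intermediate
21 | 2-(3-hydroxy-4,5-dimethoxyphenyl)-6,7,8-trimethoxy-4H-chromen-4-one | COc1cc(-c2cc(=O)c3cc(OC)c(OC)c(OC)c3o2)cc(O)c1OC | target

Total step count: 10. Longest linear sequence: 7 steps (1, 2, 4, 5, 8, 9, 10).

Steps most likely to fail

1. **Step 8 (labelled step).**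
   - **What may go wrong:** Tin-to-palladium transfer from the stannane next to the carbonyl may be too slow, so that the chloride decomposes first. Coupling may occur at the methoxy-bearing allyl terminus. The ketene may be captured or may oligomerise before it closes onto the electron-poor C6.
   - **Fallback (known chemistry):** This is a Baker–Venkataraman flavone synthesis, setting out from 4 and coming back at 20. Commercial 2,3,4-trimethoxyphenol is C-acetylated ortho to the hydroxyl (AcOH, BF3·OEt2, 90 °C) to 1-(2-hydroxy-3,4,5-trimethoxyphenyl)ethan-1-one F1. Acid chloride 4 acylates its phenol (pyridine, DMAP cat, rt) to 6-acetyl-2,3,4-trimethoxyphenyl 3-(benzyloxy)-4,5-dimethoxybenzoate F2. KOH in pyridine at 50 °C moves the aroyl group from oxygen to the acetyl carbon, giving 1-[3-(benzyloxy)-4,5-dimethoxyphenyl]-3-(2-hydroxy-3,4,5-trimethoxyphenyl)propane-1,3-dione F3. Cyclodehydration (p-TsOH cat, toluene, reflux) should then give 20, which continues with step 10.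

2. **Step 7.**
   - **What may go wrong:** The activated carbinol may ionise to the stabilised oxocyclobutenyl cation, followed by chloride attack at the methoxy-bearing carbon and loss of a methyl group. The product may also hydrolyse on handling.
   - **Fallback:** It sets out from 13 and comes back at 19. Substitution at carbon is avoided altogether, and the hydroxyl is acylated under basic conditions (Ac2O, pyridine, DMAP cat, CH2Cl2, 0 °C) to the storable allylic ester 2,3-dimethoxy-4-oxocyclobut-2-en-1-yl acetate F4 (racemic). F4 replaces 15 in the coupling with 11 under the conditions known for allylic acetates and stannanes (Pd2(dba)3, LiCl, DMF, rt to 50 °C, then 100 °C). This should form 16 and, by the same thermal cascade, 19.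

3. **Step 5.**
   - **What may go wrong:** The bromide may homocouple with freshly formed stannane. Reductive loss of bromine and protodestannylation during purification are also possible.
   - **Fallback:** It sets out from 10 and comes back at 11. Palladium catalysis is replaced by polar halogen–metal exchange, as practised on α-halo-β-oxy enones such as 5-iodo-1,3-dioxin-4-ones and 5-iodouracils. Treatment with iPrMgCl·LiCl (THF, −40 °C) should give {6-[3-(benzyloxy)-4,5-dimethoxyphenyl]-4-oxo-4H-pyran-3-yl}magnesium chloride F5. This is quenched cold with Bu3SnCl to give 11, which is filtered through neutral alumina.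

Further compounds
F1 | step 8 | 1-(2-hydroxy-3,4,5-trimethoxyphenyl)ethan-1-one | CC(=O)c1cc(OC)c(OC)c(OC)c1O
F2 | step 8 | 6-acetyl-2,3,4-trimethoxyphenyl 3-(benzyloxy)-4,5-dimethoxybenzoate | CC(=O)c1cc(OC)c(OC)c(OC)c1OC(=O)c1cc(OC)c(OC)c(OCc2ccccc2)c1
F3 | step 8 | 1-[3-(benzyloxy)-4,5-dimethoxyphenyl]-3-(2-hydroxy-3,4,5-trimethoxyphenyl)propane-1,3-dione | COc1cc(C(=O)CC(=O)c2cc(OC)c(OC)c(OCc3ccccc3)c2)c(O)c(OC)c1OC
F4 | step 7 | 2,3-dimethoxy-4-oxocyclobut-2-en-1-yl acetate (racemic) | COC1=C(OC)C(OC(C)=O)C1=O
F5 | step 5 | {6-[3-(benzyloxy)-4,5-dimethoxyphenyl]-4-oxo-4H-pyran-3-yl}magnesium chloride | COc1cc(-c2cc(=O)c([Mg]Cl)co2)cc(OCc2ccccc2)c1OC
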